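**Retrosynthetic overview**

1. Target 35 ⇐ primary acetylation and desilylation of butenolide 33 ⇐ furan 30 (singlet-oxygen oxidation, NaBH4) ⇐ 2,5-dihydrofuran-fused cyclooctenol 29.
2. 29 ⇐ one-pot union of allylic carbamate 14 (three ring carbons) and cyclopropyl boronate 23 (five ring carbons): a 1,2-shift from boron to carbon joins the cyclopropane CH to the future butenolide α-carbon, then intramolecular allylboration joins the side-chain-bearing ring CH to the carbinol carbon and closes the cyclooctene.
3. Enabling feature: in the eight-membered ring the array cyclopropane CH–C(α)=C(β)–CH(side chain)–CH(OH) is a homoallylic alcohol whose alkene carbon carries the cyclopropyl group, the imprint of an α-substituted allylboron adding to an aldehyde; the cis-fused cyclopropane and the five-membered oxacycle hold five of the eight ring atoms in place.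
4. 14 ⇐ rhodium-catalysed reductive cyclisation of alkynal 12 (oxolane, E-alkylidene, carbinol) ⇐ copper-catalysed SN2' alkynylation and B-alkyl Suzuki–Miyaura coupling; 23 ⇐ (S)-but-3-yn-2-ol via Z-alkenylboronate, hydroxyl-directed Simmons–Smith reaction and iminium transfer hydrogenation.
5. Ring order: cyclopropane (fragment 2) and oxolane (fragment 1), then cyclooctene (key step), then furan and finally butenolide from the oxacycle.

Key step: step 16

Remark (assumption on the stereochemical course): borylation of the lithiated carbamate by the pinacol boronate is taken to go with retention and the 1,2-shift with inversion at carbon, as is usual for pinacol boronic esters; were borylation to invert, the 3S carbinol from the antipodal ligand in step 7 would be carried forward instead.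

**Route**

Step 1
Reactants: 1 (Z)-but-2-ene-1,4-diol
Product: 2 (Z)-4-[(tert-butyldiphenylsilyl)oxy]but-2-en-1-ol
Conditions: NaH (1.0 equiv), THF, 0 °C; tBuPh2SiCl, 0 °C → rt
Reagents that add atoms: tert-butyl(chloro)diphenylsilane, CC(C)(C)[Si](Cl)(c1ccccc1)c1ccccc1
Why: O-silylation of the monosodium alkoxide of a symmetrical diol should stop at the mono-ether because the mono-alkoxide reacts as it forms; no stereocentre is created.

Step 2
Reactants: 2 (Z)-4-[(tert-butyldiphenylsilyl)oxy]but-2-en-1-ol
Product: 3 (Z)-4-[(tert-butyldiphenylsilyl)oxy]but-2-en-1-yl diethyl phosphate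
Conditions: (EtO)2P(O)Cl, Et3N, DMAP (cat.), CH2Cl2, 0 °C
Reagents that add atoms: diethyl chlorophosphate, CCOP(=O)(Cl)OCC
Why: Phosphorylation of the primary allylic alcohol gives the leaving group needed for copper-catalysed allylic substitution.

Step 3
Reactants: 4 2,2-diethoxyethan-1-ol; 5 3-bromoprop-1-yne
Product: 6 3-(2,2-diethoxyethoxy)prop-1-yne
Conditions: NaH, THF, 0 °C; 5, Bu4NI (cat.), 0 °C → rt
Reagents that add atoms: none
Why: Williamson ether synthesis with a primary propargylic bromide.

Step 4
Reactants: 6 3-(2,2-diethoxyethoxy)prop-1-yne; 3 (Z)-4-[(tert-butyldiphenylsilyl)oxy]but-2-en-1-yl diethyl phosphate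
Product: 8 tert-butyl{[(2S)-5-(2,2-diethoxyethoxy)-2-ethenylpent-3-yn-1-yl]oxy}diphenylsilane, via alkynylalane 7 (not isolated)
Conditions: iBu2AlH, Et3N (5 mol%), hexane, 55 °C; then 3, CuCl2·2H2O (5 mol%), chiral imidazolinium sulfonate (NHC precursor, 5 mol%, antipode giving 2S), THF, −30 °C
Reagents that add atoms: none
Why: Copper-catalysed enantioselective allylic substitution (SN2') of an allylic phosphate by an alkynylaluminium reagent; the NHC–copper catalyst delivers the alkynyl group to the carbon bearing the silyloxymethyl group and sets the side-chain stereocentre (2S) by catalyst control.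

Step 5
Reactants: 8 tert-butyl{[(2S)-5-(2,2-diethoxyethoxy)-2-ethenylpent-3-yn-1-yl]oxy}diphenylsilane; 9 1-bromo-2-methylprop-1-ene
Product: 11 tert-butyl{[(2S)-2-[3-(2,2-diethoxyethoxy)prop-1-yn-1-yl]-6-methylhept-5-en-1-yl]oxy}diphenylsilane, via alkylborane 10 (not isolated)
Conditions: 9-BBN, THF, 0 °C → rt; then 9, Pd(dppf)Cl2 (5 mol%), K3PO4, DMF/H2O, rt
Reagents that add atoms: none
Why: Anti-Markovnikov hydroboration of the monosubstituted alkene (faster than the hindered internal alkyne) followed by B-alkyl Suzuki–Miyaura coupling builds the 4-methylpent-3-enyl chain without touching the stereocentre.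

Step 6
Reactants: 11 tert-butyl{[(2S)-2-[3-(2,2-diethoxyethoxy)prop-1-yn-1-yl]-6-methylhept-5-en-1-yl]oxy}diphenylsilane
Product: 12 2-{[(4S)-4-{[(tert-butyldiphenylsilyl)oxy]methyl}-8-methylnon-7-en-2-yn-1-yl]oxy}acetaldehyde
Conditions: 1 M aq. HCl, THF, rt
Reagents that add atoms: water, O
Why: Acid hydrolysis of the diethyl acetal; the silyl ether, alkyne and trisubstituted alkene should be stable to dilute acid at room temperature.

Step 7
Reactants: 12 2-{[(4S)-4-{[(tert-butyldiphenylsilyl)oxy]methyl}-8-methylnon-7-en-2-yn-1-yl]oxy}acetaldehyde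
Product: 13 (3R,4E)-4-[(2S)-2-{[(tert-butyldiphenylsilyl)oxy]methyl}-6-methylhept-5-en-1-ylidene]oxolan-3-ol
Conditions: [Rh(cod)2]OTf (5 mol%), Cl,MeO-BIPHEP (5 mol%, antipode giving 3R), Ph3CCO2H (5 mol%), H2 (1 atm), ClCH2CH2Cl, 45 °C
Reagents that add atoms: none
Why: Rhodium-catalysed hydrogen-mediated reductive cyclisation of an alkynal: oxidative coupling of alkyne and aldehyde to an oxarhodacyclopentene and hydrogenolysis give the oxolane, syn addition across the alkyne fixes the E-alkylidene geometry and the chiral bisphosphine sets the carbinol centre (3R).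

Step 8
Reactants: 13 (3R,4E)-4-[(2S)-2-{[(tert-butyldiphenylsilyl)oxy]methyl}-6-methylhept-5-en-1-ylidene]oxolan-3-ol
Product: 14 (3R,4E)-4-[(2S)-2-{[(tert-butyldiphenylsilyl)oxy]methyl}-6-methylhept-5-en-1-ylidene]oxolan-3-yl N,N-di(propan-2-yl)carbamate
Conditions: NaH, THF, 0 °C; iPr2NCOCl, 60 °C
Reagents that add atoms: N,N-di(propan-2-yl)carbamoyl chloride, CC(C)N(C(C)C)C(=O)Cl
Why: O-Carbamoylation of the sodium alkoxide installs the directing and leaving group for lithiation–borylation.

Step 9
Reactants: 15 (2S)-but-3-yn-2-ol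
Product: 16 (2S)-4-(4,4,5,5-tetramethyl-1,3,2-dioxaborolan-2-yl)but-3-yn-2-ol
Conditions: nBuLi (2.1 equiv), THF, −78 °C; iPrOBpin, −78 °C; HCl in Et2O, −78 °C → rt
Reagents that add atoms: 2-isopropoxy-4,4,5,5-tetramethyl-1,3,2-dioxaborolane, CC(C)OB1OC(C)(C)C(C)(C)O1
Why: Borylation of the lithium acetylide (formed beside the lithium alkoxide) with an alkoxyboronate and acidic release gives the alkynylboronate with the carbinol centre untouched.

Step 10
Reactants: 16 (2S)-4-(4,4,5,5-tetramethyl-1,3,2-dioxaborolan-2-yl)but-3-yn-2-ol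
Product: 17 (2S,3Z)-4-(4,4,5,5-tetramethyl-1,3,2-dioxaborolan-2-yl)but-3-en-2-ol
Conditions: H2 (1 atm), Pd/CaCO3 poisoned with Pb(OAc)2, pyridine, 1,4-dioxane, rt
Reagents that add atoms: none
Why: cis-Semihydrogenation of the alkynylboronate on poisoned palladium gives the Z-alkenylboronate, which is used crude because it can cyclise to an oxaborole on standing.

Step 11
Reactants: 17 (2S,3Z)-4-(4,4,5,5-tetramethyl-1,3,2-dioxaborolan-2-yl)but-3-en-2-ol
Product: 18 (1S)-1-[(1S,2R)-2-(4,4,5,5-tetramethyl-1,3,2-dioxaborolan-2-yl)cyclopropyl]ethan-1-ol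
Conditions: Et2Zn, CH2I2, CH2Cl2, −10 °C → rt
Reagents that add atoms: diiodomethane, ICI
Why: Hydroxyl-directed Simmons–Smith cyclopropanation: in the conformer that minimises allylic 1,3-strain the zinc alkoxide delivers methylene to the alkene face syn to oxygen, so the S carbinol sets both ring centres (1S,2R), and the cis relationship follows stereospecifically from the Z-alkene.

Step 12
Reactants: 18 (1S)-1-[(1S,2R)-2-(4,4,5,5-tetramethyl-1,3,2-dioxaborolan-2-yl)cyclopropyl]ethan-1-ol
Product: 19 1-[(1S,2R)-2-(4,4,5,5-tetramethyl-1,3,2-dioxaborolan-2-yl)cyclopropyl]ethan-1-one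
Conditions: Dess–Martin periodinane, NaHCO3, CH2Cl2, 0 °C → rt
Reagents that add atoms: none
Why: Dess–Martin oxidation of the secondary alcohol under buffered conditions; the carbinol centre has done its work and the ring centres should not epimerise because enolisation toward the cyclopropane is disfavoured.

Step 13
Reactants: 19 1-[(1S,2R)-2-(4,4,5,5-tetramethyl-1,3,2-dioxaborolan-2-yl)cyclopropyl]ethan-1-one
Product: 21 3-[(1S,2R)-2-(4,4,5,5-tetramethyl-1,3,2-dioxaborolan-2-yl)cyclopropyl]but-2-enal (E/Z mixture), via unsaturated imine 20 (not isolated)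
Conditions: diethyl [2-(cyclohexylamino)ethenyl]phosphonate, NaH, THF, 0 → 50 °C; then aq. oxalic acid, rt
Reagents that add atoms: diethyl [2-(cyclohexylamino)ethenyl]phosphonate, CCOP(=O)(OCC)C=CNC1CCCCC1; water, O
Why: Horner–Wadsworth–Emmons-type formyl-olefination with a metallated β-imino phosphonate and hydrolysis of the unsaturated imine gives the enal as an E/Z mixture, which is acceptable for the next step.

Step 14
Reactants: 21 3-[(1S,2R)-2-(4,4,5,5-tetramethyl-1,3,2-dioxaborolan-2-yl)cyclopropyl]but-2-enal
Product: 22 (3S)-3-[(1S,2R)-2-(4,4,5,5-tetramethyl-1,3,2-dioxaborolan-2-yl)cyclopropyl]butanal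
Conditions: 2-tert-butyl-3-methylimidazolidin-4-one·Cl3CCO2H (20 mol%, antipode giving 3S), Hantzsch ester, CHCl3, −30 °C
Reagents that add atoms: none
Why: Imidazolidinone-catalysed iminium transfer hydrogenation with a Hantzsch ester is stereoconvergent, because the E and Z iminium ions interconvert before hydride transfer, and the catalyst sets the methyl-bearing centre (3S).

Step 15
Reactants: 22 (3S)-3-[(1S,2R)-2-(4,4,5,5-tetramethyl-1,3,2-dioxaborolan-2-yl)cyclopropyl]butanal
Product: 23 2-[(1R,2S)-2-[(2S)-4,4-dimethoxybutan-2-yl]cyclopropyl]-4,4,5,5-tetramethyl-1,3,2-dioxaborolane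
Conditions: HC(OMe)3, MeOH, PPTS (cat.), rt
Reagents that add atoms: trimethyl orthoformate, COC(OC)OC
Why: Acetalisation masks the aldehyde against the organolithium chemistry of the key step while the pinacol boronate is inert to methanol and mild acid.

Step 16
Reactants: 14 (3R,4E)-4-[(2S)-2-{[(tert-butyldiphenylsilyl)oxy]methyl}-6-methylhept-5-en-1-ylidene]oxolan-3-yl N,N-di(propan-2-yl)carbamate; 23 2-[(1R,2S)-2-[(2S)-4,4-dimethoxybutan-2-yl]cyclopropyl]-4,4,5,5-tetramethyl-1,3,2-dioxaborolane
Product: 29 cyclooctenol fused to 2,5-dihydrofuran and cyclopropane (target skeleton; CH2 in place of the lactone C=O; tert-butyldiphenylsilyl ether in place of the acetate; all six stereocentres as in the target), via lithiated carbamate 24 (not isolated), via boronate complex 25 (not isolated), via allylboronate acetal 26 (not isolated), via allylboronate aldehyde 27 (not isolated), via borate ester 28 (not isolated)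
Conditions: sBuLi, TMEDA, Et2O, −78 °C; then 23, −78 → 35 °C; then THF (5 mM), 1 M aq. HCl, rt → 45 °C
Reagents that add atoms: water, O
Why: Proposed new method: deprotonation of 14 with retention gives the chelated allyllithium 24, borylation by 23 gives boronate 25, and on warming the cyclopropyl carbon shifts from boron to carbon (retention at the cyclopropane, inversion at the former carbinol carbon, carbamate expelled) to give tertiary allylboronate 26 and with it the bond from the future butenolide α-carbon to the cyclopropane; after acid unmasking of the aldehyde (27) the carbon-bound boron transfers the allyl unit to the tethered aldehyde with allylic transposition, forming the bond between the side-chain-bearing ring CH and the carbinol carbon. The closest known chemistry is the lithiation–borylation of secondary allylic carbamates to tertiary allylboronic esters and their three-component allylation of added aldehydes; what is new is that the migrating group carries the aldehyde, so that the allyl transfer closes a ring. The cyclooctene is closed in the allylboration by attack of the exocyclic alkylidene carbon on the aldehyde through a boat-like B–O–C–C–C–C array bridged by the four-carbon tether (a bicyclo[4.2.2]-type transition state), which turns the exocyclic alkene into the tetrasubstituted endocyclic one shared by the five- and eight-membered rings. The ring CH centre is set by suprafacial chirality transfer from the boron-bearing carbon (fixed by the 3R carbinol of step 7) together with the E-alkylidene geometry, and the carbinol centre by the closed transition state in which the tether forces the aldehyde chain toward the cyclopropane, so that side chain and hydroxyl end up anti along the chain and cis on the ring. The step needs γ- over α-attack, secured because a carbon-bound allylboronate reacts only with transposition; ring closure over oligomerisation, secured by dilution and by the cis-cyclopropane and the oxolane fixing five of the eight ring atoms; and stereoretentive migration, which is inherent to the 1,2-metalate shift.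

Step 17
Reactants: 29 cyclooctenol fused to 2,5-dihydrofuran and cyclopropane
Product: 30 corresponding 3,4-fused furan (free ring alcohol; tert-butyldiphenylsilyl ether)
Conditions: DDQ, 1,4-dioxane, rt
Reagents that add atoms: none
Why: Dehydrogenation of the 2,5-dihydrofuran by DDQ is driven by aromatisation and should leave the alcohol, silyl ether, cyclopropane and side-chain alkene untouched.

Step 18
Reactants: 30 3,4-fused furan
Product: 33 O-silylated deacetyl target (butenolide; tert-butyldiphenylsilyl ether), via endoperoxide 31 (not isolated), via hydroxybutenolide 32 (not isolated)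
Conditions: O2, hν, rose bengal (cat.), iPr2NEt, CH2Cl2, −78 °C; then NaBH4, EtOH, 0 °C; then 1 M aq. HCl
Reagents that add atoms: dioxygen, O=O
Why: [4+2] addition of singlet oxygen to the furan and amine-induced Kornblum–DeLaMare opening of the endoperoxide, in which the base should remove the less hindered bridgehead hydrogen next to the cyclopropyl-bearing carbon and so place the carbonyl there, then borohydride reduction of the lactol (as its aldehyde tautomer) and relactonisation give the butenolide.

Step 19
Reactants: 33 O-silylated deacetyl target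
Product: 34 deacetyl target (primary and secondary alcohol)
Conditions: Bu4NF, AcOH, THF, 0 °C → rt
Reagents that add atoms: none
Why: Fluoride cleavage of the silyl ether, buffered with acetic acid so that the butenolide and its base-sensitive γ-positions are not affected.

Step 20
Reactants: 34 deacetyl target
Product: 35 target CNP0267808.2
Conditions: Ac2O (1.1 equiv), 2,4,6-collidine, CH2Cl2, −40 → 0 °C
Reagents that add atoms: acetic anhydride, CC(=O)OC(C)=O
Why: Kinetically selective acylation of the primary alcohol in the presence of the hindered secondary ring alcohol with a limited amount of anhydride and a hindered pyridine base should give the target.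

**Compound list**

1 | (Z)-but-2-ene-1,4-diol | OC/C=C\CO | starting material
2 | (Z)-4-[(tert-butyldiphenylsilyl)oxy]but-2-en-1-ol | CC(C)(C)[Si](c1ccccc1)(c1ccccc1)OC/C=C\CO | intermediate
3 | (Z)-4-[(tert-butyldiphenylsilyl)oxy]but-2-en-1-yl diethyl phosphate | CC(C)(C)[Si](c1ccccc1)(c1ccccc1)OC/C=C\COP(=O)(OCC)OCC | intermediate
4 | 2,2-diethoxyethan-1-ol | CCOC(CO)OCC | starting material
5 | 3-bromoprop-1-yne | C#CCBr | starting material
6 | 3-(2,2-diethoxyethoxy)prop-1-yne | C#CCOCC(OCC)OCC | intermediate
7 | [3-(2,2-diethoxyethoxy)prop-1-yn-1-yl]bis(2-methylpropyl)alumane | CC(C)C[Al](CC(C)C)C#CCOCC(OCC)OCC | intermediate (not isolated)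
8 | tert-butyl{[(2S)-5-(2,2-diethoxyethoxy)-2-ethenylpent-3-yn-1-yl]oxy}diphenylsilane | CC(C)(C)[Si](c1ccccc1)(c1ccccc1)OC[C@@H](C=C)C#CCOCC(OCC)OCC | intermediate
9 | 1-bromo-2-methylprop-1-ene | CC(C)=CBr | starting material
10 | B-alkyl-9-borabicyclo[3.3.1]nonane from 8 (boron on the terminal carbon of the former ethenyl group; 2S) | CC(C)(C)[Si](c1ccccc1)(c1ccccc1)OC[C@@H](CCB1C2CCCC1CCC2)C#CCOCC(OCC)OCC | intermediate (not isolated)
11 | tert-butyl{[(2S)-2-[3-(2,2-diethoxyethoxy)prop-1-yn-1-yl]-6-methylhept-5-en-1-yl]oxy}diphenylsilane | CC(C)(C)[Si](c1ccccc1)(c1ccccc1)OC[C@@H](CCC=C(C)C)C#CCOCC(OCC)OCC | intermediate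
12 | 2-{[(4S)-4-{[(tert-butyldiphenylsilyl)oxy]methyl}-8-methylnon-7-en-2-yn-1-yl]oxy}acetaldehyde | CC(C)(C)[Si](c1ccccc1)(c1ccccc1)OC[C@@H](CCC=C(C)C)C#CCOCC=O | intermediate
13 | (3R,4E)-4-[(2S)-2-{[(tert-butyldiphenylsilyl)oxy]methyl}-6-methylhept-5-en-1-ylidene]oxolan-3-ol | CC(C)(C)[Si](c1ccccc1)(c1ccccc1)OC[C@@H](CCC=C(C)C)/C=C1\COC[C@@H]1O | intermediate
14 | (3R,4E)-4-[(2S)-2-{[(tert-butyldiphenylsilyl)oxy]methyl}-6-methylhept-5-en-1-ylidene]oxolan-3-yl N,N-di(propan-2-yl)carbamate | CC(C)(C)[Si](c1ccccc1)(c1ccccc1)OC[C@@H](CCC=C(C)C)/C=C1\COC[C@@H]1OC(=O)N(C(C)C)C(C)C | intermediate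
15 | (2S)-but-3-yn-2-ol | C[C@H](O)C#C | starting material
16 | (2S)-4-(4,4,5,5-tetramethyl-1,3,2-dioxaborolan-2-yl)but-3-yn-2-ol | C[C@H](O)C#CB1OC(C)(C)C(C)(C)O1 | intermediate
17 | (2S,3Z)-4-(4,4,5,5-tetramethyl-1,3,2-dioxaborolan-2-yl)but-3-en-2-ol | C[C@H](O)/C=C\B1OC(C)(C)C(C)(C)O1 | intermediate
18 | (1S)-1-[(1S,2R)-2-(4,4,5,5-tetramethyl-1,3,2-dioxaborolan-2-yl)cyclopropyl]ethan-1-ol | CC1(C)OB(OC1(C)C)[C@@H]2C[C@@H]2[C@H](C)O | intermediate
19 | 1-[(1S,2R)-2-(4,4,5,5-tetramethyl-1,3,2-dioxaborolan-2-yl)cyclopropyl]ethan-1-one | CC1(C)OB(OC1(C)C)[C@@H]2C[C@@H]2C(C)=O | intermediate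
20 | N-cyclohexyl imine of enal 21 | CC1(C)OB(OC1(C)C)[C@@H]2C[C@@H]2C(C)=CC=NC3CCCCC3 | intermediate (not isolated)
21 | 3-[(1S,2R)-2-(4,4,5,5-tetramethyl-1,3,2-dioxaborolan-2-yl)cyclopropyl]but-2-enal (E/Z mixture) | CC1(C)OB(OC1(C)C)[C@@H]2C[C@@H]2C(C)=CC=O | intermediate
22 | (3S)-3-[(1S,2R)-2-(4,4,5,5-tetramethyl-1,3,2-dioxaborolan-2-yl)cyclopropyl]butanal | CC1(C)OB(OC1(C)C)[C@@H]2C[C@@H]2[C@@H](C)CC=O | intermediate
23 | 2-[(1R,2S)-2-[(2S)-4,4-dimethoxybutan-2-yl]cyclopropyl]-4,4,5,5-tetramethyl-1,3,2-dioxaborolane | CC1(C)OB(OC1(C)C)[C@@H]2C[C@@H]2[C@@H](C)CC(OC)OC | intermediate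
24 | 3-lithio derivative of 14 (lithium on the carbamate-bearing ring carbon, in the place of the former hydrogen) | CC(C)(C)[Si](c1ccccc1)(c1ccccc1)OC[C@@H](CCC=C(C)C)/C=C1\COC[C@]1([Li])OC(=O)N(C(C)C)C(C)C | intermediate (not isolated)
25 | lithium boronate complex of 24 and 23 (tetracoordinate boron on the carbamate-bearing carbon) | CC(C)(C)[Si](c1ccccc1)(c1ccccc1)OC[C@@H](CCC=C(C)C)/C=C1\COC[C@@]1(OC(=O)N(C(C)C)C(C)C)[B-]2(OC(C)(C)C(C)(C)O2)[C@@H]3C[C@@H]3[C@@H](C)CC(OC)OC.[Li+] | intermediate (not isolated)
26 | tertiary allylboronate: oxolane carbon 3 carries the pinacol boronate and the cyclopropyl group; dimethyl acetal intact | CC(C)(C)[Si](c1ccccc1)(c1ccccc1)OC[C@@H](CCC=C(C)C)/C=C1\COC[C@@]1(B2OC(C)(C)C(C)(C)O2)[C@@H]3C[C@@H]3[C@@H](C)CC(OC)OC | intermediate (not isolated)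
27 | tertiary allylboronate with free aldehyde | CC(C)(C)[Si](c1ccccc1)(c1ccccc1)OC[C@@H](CCC=C(C)C)/C=C1\COC[C@@]1(B2OC(C)(C)C(C)(C)O2)[C@@H]3C[C@@H]3[C@@H](C)CC=O | intermediate (not isolated)
28 | pinacol borate ester of 29 | CC(C)(C)[Si](c1ccccc1)(c1ccccc1)OC[C@@H](CCC=C(C)C)[C@@H]1C2=C(COC2)[C@@H]3C[C@@H]3[C@@H](C)C[C@@H]1OB4OC(C)(C)C(C)(C)O4 | intermediate (not isolated)
29 | cyclooctenol fused to 2,5-dihydrofuran and cyclopropane: target skeleton with CH2 in place of the lactone C=O and tert-butyldiphenylsilyl ether in place of the acetate; stereocentres as in the target | CC(C)(C)[Si](c1ccccc1)(c1ccccc1)OC[C@@H](CCC=C(C)C)[C@@H]1C2=C(COC2)[C@@H]3C[C@@H]3[C@@H](C)C[C@@H]1O | intermediate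
30 | corresponding 3,4-fused furan | CC(C)(C)[Si](c1ccccc1)(c1ccccc1)OC[C@@H](CCC=C(C)C)[C@@H]1c2cocc2[C@@H]3C[C@@H]3[C@@H](C)C[C@@H]1O | intermediate
31 | furan endoperoxide of 30 | CC(C)(C)[Si](c1ccccc1)(c1ccccc1)OC[C@@H](CCC=C(C)C)[C@@H]1C2=C(C4OOC2O4)[C@@H]3C[C@@H]3[C@@H](C)C[C@@H]1O | intermediate (not isolated)
32 | γ-hydroxybutenolide (lactol carbon next to the side-chain-bearing carbon; carbonyl next to the cyclopropyl-bearing carbon) | CC(C)(C)[Si](c1ccccc1)(c1ccccc1)OC[C@@H](CCC=C(C)C)[C@@H]1C2=C(C(=O)OC2O)[C@@H]3C[C@@H]3[C@@H](C)C[C@@H]1O | intermediate (not isolated)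
33 | O-tert-butyldiphenylsilyl deacetyl target (butenolide) | CC(C)(C)[Si](c1ccccc1)(c1ccccc1)OC[C@@H](CCC=C(C)C)[C@@H]1C2=C(C(=O)OC2)[C@@H]3C[C@@H]3[C@@H](C)C[C@@H]1O | intermediate
34 | deacetyl target (diol) | OC[C@@H](CCC=C(C)C)[C@@H]1C2=C(C(=O)OC2)[C@@H]3C[C@@H]3[C@@H](C)C[C@@H]1O | intermediate
35 | CNP0267808.2 | CC(=O)OC[C@@H](CCC=C(C)C)[C@@H]1C2=C(C(=O)OC2)[C@@H]2C[C@@H]2[C@@H](C)C[C@@H]1O | target

**Step count and risks**

Total step count: 20. Longest linear sequence: 12 steps (steps 9–15, then 16–20; the branch through steps 1, 2, 4–8 and 16–20 is equally long).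

Steps most likely to fail:

1. Step 16 (proposed new method). The bridged transition state may make the intramolecular allyl transfer slower than intermolecular allylboration (oligomerisation), protodeboronation or a 1,3-boron shift. The lithiated carbamate may also ring-open by β-elimination before it is borylated, and the pairing of the boron-bearing centre with the cyclopropane and methyl centres may be mismatched, so that ring closure stalls. Fallback with known chemistry, setting out from 14 and 22 and returning at 29: 14 is lithiated (sBuLi, TMEDA, Et2O, −78 °C), transmetallated with ClTi(OiPr)3 (inversion) and added to aldehyde 22. This homoaldol reaction of the titanated allyl carbamate forms the bond between the ring CH and the carbinol carbon through a chair transition state and should give the anti homoaldol adduct F1, an enol carbamate of the 2,5-dihydrofuran that still carries the cyclopropyl boronate. An intramolecular Suzuki–Miyaura coupling of the enol carbamate C–O bond with the cyclopropylboronate (Ni(cod)2, PCy3, K3PO4, toluene, 80 °C, high dilution) then forms the bond to the cyclopropane and closes the eight-membered ring to 29.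

2. Step 18. The base-induced opening of the endoperoxide may show poor regioselectivity (carbonyl formed at the wrong furan α-carbon), and singlet oxygen may undergo a competing ene reaction with the trisubstituted side-chain alkene. Fallback, setting out from 30 and returning at 33: photooxygenation without amine (O2, hν, rose bengal, CH2Cl2, −78 °C) lets the neighbouring ring hydroxyl open endoperoxide 31 at the α-carbon next to the side-chain-bearing carbon, the only one it can reach through a five-membered ring. This gives the hydroperoxy acetal F2. Ac2O/pyridine dehydrates the hydroperoxide to the lactone carbonyl and gives the bridged alkoxybutenolide F3, in which the carbonyl position is fixed by the tether. Aqueous NaOH/THF opens this pseudo-ester to the aldehyde acid, NaBH4 reduces the aldehyde and acidification relactonises to 33.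

3. Step 11. Methylene transfer to the electron-poor alkenylboronate may be sluggish, and pinacol may be lost by cyclisation of the Z-hydroxyalkenyl boronate to an oxaborole, which would erode conversion and facial selectivity. Fallback, setting out from 15 and returning at 18 (boron introduced after the ring is made): iodination of the alkyne (N-iodosuccinimide, AgNO3, acetone) gives the iodoalkyne F4. Diimide reduction (2-nitrobenzenesulfonyl hydrazide, Et3N) gives the (Z)-iodoalkenol F5. Hydroxyl-directed Simmons–Smith cyclopropanation (Et2Zn, CH2I2, CH2Cl2) gives the cis-iodocyclopropyl carbinol F6 with the same facial sense. Iodine–lithium exchange on its lithium alkoxide (tBuLi, Et2O, −78 °C; the cyclopropyllithium is configurationally stable) and trapping with iPrOBpin give 18.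

**Further compounds**

F1 | step 16 | anti homoaldol adduct: 4-[(carbamoyl)oxy]-2,5-dihydrofuran-3-yl group on the new ring-CH centre, free secondary alcohol, cyclopropyl pinacol boronate intact | CC(C)(C)[Si](c1ccccc1)(c1ccccc1)OC[C@@H](CCC=C(C)C)[C@H](C1=C(OC(=O)N(C(C)C)C(C)C)COC1)[C@@H](O)C[C@H](C)[C@H]1C[C@H]1B1OC(C)(C)C(C)(C)O1
F2 | step 18 | hydroperoxy acetal: ring oxygen of the carbinol bonded to the furan-derived carbon next to the side-chain-bearing carbon; hydroperoxide on the other oxygenated carbon | CC(C)(C)[Si](c1ccccc1)(c1ccccc1)OC[C@@H](CCC=C(C)C)[C@@H]1C2=C(C(OO)OC2O3)[C@@H]2C[C@@H]2[C@@H](C)C[C@@H]13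
F3 | step 18 | bridged alkoxybutenolide (pseudo-ester) from F2 | CC(C)(C)[Si](c1ccccc1)(c1ccccc1)OC[C@@H](CCC=C(C)C)[C@@H]1C2=C(C(=O)OC2O3)[C@@H]2C[C@@H]2[C@@H](C)C[C@@H]13
F4 | step 11 | (2S)-4-iodobut-3-yn-2-ol | C[C@H](O)C#CI
F5 | step 11 | (2S,3Z)-4-iodobut-3-en-2-ol | C[C@H](O)/C=C\I
F6 | step 11 | (1S)-1-[(1R,2R)-2-iodocyclopropyl]ethan-1-ol | I[C@@H]1C[C@@H]1[C@H](C)O
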